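**Retrosynthetic overview**
1. Target 19 ⇒ (2S,3S)-alcohol 12 + (Z)-acid 17 by esterification; 17 comes from 3-methylfuran-2(5H)-one, whose ring fixes the Z geometry.
2. 12 ⇒ racemic 3-ketone 11 ⇒ alcohol mixture 10; a Ru transfer hydrogenation with dynamic kinetic resolution sets C2 and C3 (cis) together.
3. 10 ⇒ aldehyde ether 7: the C2–C3 bond and the dihydrofuran ring (the only ring made; the benzene ring is bought) form by photochemical 1,6-hydrogen transfer and recombination of the resulting 1,5-biradical.
4. 7 ⇒ resorcinol by formylation, C-acetylation and acidity-controlled O-methallylation.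

Assumption: the SMILES is read as the cis-(2S,3S)-dihydrobenzofuran carrying a (Z)-4-acetoxy-2-methylbut-2-enoate on O3; Ac2O, DMF and water are treated as reagents.

**Step 1**
Reactants: 1 resorcinol
Product: 3 2,4-dihydroxybenzaldehyde, via iminium chloride 2 (not isolated)
Conditions: POCl3, DMF, MeCN, −15 °C to rt; then H2O, 50 °C
Reagents that add atoms: N,N-dimethylformamide CN(C)C=O; water O
Why: Vilsmeier–Haack formylation goes para to one OH and ortho to the other, and the iminium salt is hydrolysed on aqueous work-up.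

**Step 2**
Reactants: 3 2,4-dihydroxybenzaldehyde
Product: 4 5-acetyl-2,4-dihydroxybenzaldehyde
Conditions: Ac2O (1.1 equiv), ZnCl2, AcOH, 120 °C; then 1 M HCl work-up
Reagents that add atoms: acetic anhydride CC(=O)OC(C)=O
Why: Nencki-type Friedel–Crafts C-acetylation under equilibrating conditions should enter at C5 (para to the 2-OH, ortho to the 4-OH, not flanked by two oxygens), the same 4,6-diacyl pattern as in the preparation of 4,6-diacetylresorcinol.

**Step 3**
Reactants: 4 5-acetyl-2,4-dihydroxybenzaldehyde; 5 3-chloro-2-methylprop-1-ene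
Product: 7 2-acetyl-4-formyl-5-[(2-methylprop-2-en-1-yl)oxy]phenyl acetate, via monoether 6 (not isolated)
Conditions: KHCO3 (1.1 equiv), NaI (cat.), DMF, 45 °C; then Ac2O, pyridine, DMAP (cat.), rt
Reagents that add atoms: acetic anhydride CC(=O)OC(C)=O
Why: Williamson etherification under one equivalent of weak base should alkylate the aldehyde-chelated 2-OH, which is roughly one pKa unit more acidic (weaker chelate) than the acetyl-chelated 4-OH; acetylating the remaining phenol in the same pot removes the o-hydroxyketone proton-transfer channel that would quench the next step.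

**Step 4**
Reactants: 7 2-acetyl-4-formyl-5-[(2-methylprop-2-en-1-yl)oxy]phenyl acetate
Product: 10 1-[3,6-dihydroxy-2-(prop-1-en-2-yl)-2,3-dihydro-1-benzofuran-5-yl]ethan-1-one (racemic cis/trans mixture), via triplet 1,5-biradical 8 (not isolated), via photocyclised acetate 9 (not isolated)
Conditions: hν (365 nm), degassed MeCN (0.01 M), 25 °C; then NH3 (7 M in MeOH), 0 °C
Reagents that add atoms: none
Why: Norrish–Yang-type photocyclisation, the known reaction type for o-alkoxybenzaldehydes: the n,π* triplet aldehyde abstracts the allylic α-oxy hydrogen (1,6-hydrogen transfer), the ketyl/α-oxyallyl biradical closes radical-to-radical at the oxygen-bearing carbon to give the five-membered ring, and ammonolysis frees the phenol; C2 and C3 are formed without control here and are both reset in step 6.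

**Step 5**
Reactants: 10 1-[3,6-dihydroxy-2-(prop-1-en-2-yl)-2,3-dihydro-1-benzofuran-5-yl]ethan-1-one
Product: 11 5-acetyl-6-hydroxy-2-(prop-1-en-2-yl)-1-benzofuran-3(2H)-one (racemic)
Conditions: Dess–Martin periodinane, pyridine, CH2Cl2, 0 °C; used without chromatography
Reagents that add atoms: none
Why: Dess–Martin oxidation of the benzylic alcohol is fast and buffered, the acyl-chelated phenol is inert to the reagent, and all four stereoisomers of 10 converge on one racemic ketone.

**Step 6**
Reactants: 11 5-acetyl-6-hydroxy-2-(prop-1-en-2-yl)-1-benzofuran-3(2H)-one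
Product: 12 1-[(2S,3S)-3,6-dihydroxy-2-(prop-1-en-2-yl)-2,3-dihydro-1-benzofuran-5-yl]ethan-1-one
Conditions: RuCl[(R,R)-TsDPEN](p-cymene) (2 mol %), HCO2H/Et3N (5:2), EtOAc, 25 °C
Reagents that add atoms: none
Why: Noyori asymmetric transfer hydrogenation with dynamic kinetic resolution: C2 racemises by enolisation while the (R,R) catalyst reduces the activated α-oxy ketone from the face giving the 3S carbinol and only in the enantiomer whose isopropenyl group is anti to the incoming hydride, so the OH ends cis and C2 is S; the chelated acetyl group and the isolated alkene should not be reduced.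

**Step 7**
Reactants: 13 3-methylfuran-2(5H)-one
Product: 16 4-methoxybenzyl (2Z)-4-acetoxy-2-methylbut-2-enoate, via sodium hydroxy carboxylate 14 (not isolated), via hydroxy ester 15 (not isolated)
Conditions: NaOH (1.0 equiv), MeOH/H2O, rt, evaporate; 4-methoxybenzyl chloride, NaI (cat.), DMF, rt; then Ac2O, pyridine, DMAP (cat.), 0 °C
Reagents that add atoms: sodium hydroxide [Na+].[OH-]; 4-methoxybenzyl chloride COc1ccc(CCl)cc1; acetic anhydride CC(=O)OC(C)=O
Why: Saponification opens the butenolide with the Z geometry fixed by the ring, carboxylate alkylation blocks the acid without activating it, and immediate acetylation caps the hydroxyl before it can re-lactonise.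

**Step 8**
Reactants: 16 4-methoxybenzyl (2Z)-4-acetoxy-2-methylbut-2-enoate
Product: 17 (2Z)-4-acetoxy-2-methylbut-2-enoic acid
Conditions: TFA, anisole, CH2Cl2, 0 °C
Reagents that add atoms: none
Why: Acidolysis of the 4-methoxybenzyl ester (cation trapped by anisole) leaves the allylic acetate and the Z alkene untouched at 0 °C.

**Step 9**
Reactants: 12 1-[(2S,3S)-3,6-dihydroxy-2-(prop-1-en-2-yl)-2,3-dihydro-1-benzofuran-5-yl]ethan-1-one; 17 (2Z)-4-acetoxy-2-methylbut-2-enoic acid
Product: 19 (2S,3S)-5-acetyl-6-hydroxy-2-(prop-1-en-2-yl)-2,3-dihydro-1-benzofuran-3-yl (2Z)-4-acetoxy-2-methylbut-2-enoate, via mixed anhydride 18 (not isolated)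
Conditions: 2,4,6-trichlorobenzoyl chloride, Et3N, toluene, 0 °C; then 12, DMAP, toluene, 0 °C to rt
Reagents that add atoms: none
Why: Yamaguchi esterification, the usual method for isomerisation-prone angelate-type acids, acylates the secondary alcohol in preference to the ketone-chelated phenol and does not touch C2 or C3; low temperature and minimal base limit Z-to-E drift and loss of the p-hydroxybenzylic ester.

**Compound list**
1 | resorcinol | Oc1cccc(O)c1 | starting material
2 | N-[(2,4-dihydroxyphenyl)methylidene]-N-methylmethanaminium chloride | C[N+](C)=Cc1ccc(O)cc1O.[Cl-] | intermediate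
3 | 2,4-dihydroxybenzaldehyde | O=Cc1ccc(O)cc1O | intermediate
4 | 5-acetyl-2,4-dihydroxybenzaldehyde | CC(=O)c1cc(C=O)c(O)cc1O | intermediate
5 | 3-chloro-2-methylprop-1-ene (methallyl chloride) | C=C(C)CCl | starting material
6 | 5-acetyl-4-hydroxy-2-[(2-methylprop-2-en-1-yl)oxy]benzaldehyde | C=C(C)COc1cc(O)c(C(C)=O)cc1C=O | intermediate
7 | 2-acetyl-4-formyl-5-[(2-methylprop-2-en-1-yl)oxy]phenyl acetate | C=C(C)COc1cc(OC(C)=O)c(C(C)=O)cc1C=O | intermediate
8 | triplet 1,5-biradical (benzylic ketyl carbon and α-oxyallyl carbon) | C=C(C)[CH]Oc1cc(OC(C)=O)c(C(C)=O)cc1[CH]O | intermediate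
9 | 5-acetyl-3-hydroxy-2-(prop-1-en-2-yl)-2,3-dihydro-1-benzofuran-6-yl acetate (racemic, cis/trans; no defined stereocentres) | C=C(C)C1Oc2cc(OC(C)=O)c(C(C)=O)cc2C1O | intermediate
10 | 1-[3,6-dihydroxy-2-(prop-1-en-2-yl)-2,3-dihydro-1-benzofuran-5-yl]ethan-1-one (racemic, cis/trans; no defined stereocentres) | C=C(C)C1Oc2cc(O)c(C(C)=O)cc2C1O | intermediate
11 | 5-acetyl-6-hydroxy-2-(prop-1-en-2-yl)-1-benzofuran-3(2H)-one (racemic) | C=C(C)C1Oc2cc(O)c(C(C)=O)cc2C1=O | intermediate
12 | 1-[(2S,3S)-3,6-dihydroxy-2-(prop-1-en-2-yl)-2,3-dihydro-1-benzofuran-5-yl]ethan-1-one (cis) | C=C(C)[C@@H]1Oc2cc(O)c(C(C)=O)cc2[C@@H]1O | intermediate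
13 | 3-methylfuran-2(5H)-one | CC1=CCOC1=O | starting material
14 | sodium (2Z)-4-hydroxy-2-methylbut-2-enoate | OC/C=C(/C)C(=O)[O-].[Na+] | intermediate
15 | 4-methoxybenzyl (2Z)-4-hydroxy-2-methylbut-2-enoate | COc1ccc(COC(=O)/C(C)=C\CO)cc1 | intermediate
16 | 4-methoxybenzyl (2Z)-4-acetoxy-2-methylbut-2-enoate | COc1ccc(COC(=O)/C(C)=C\COC(C)=O)cc1 | intermediate
17 | (2Z)-4-acetoxy-2-methylbut-2-enoic acid | CC(=O)OC/C=C(/C)C(=O)O | intermediate
18 | (2Z)-4-acetoxy-2-methylbut-2-enoic 2,4,6-trichlorobenzoic anhydride | CC(=O)OC/C=C(/C)C(=O)OC(=O)c1c(Cl)cc(Cl)cc1Cl | intermediate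
19 | (2S,3S)-5-acetyl-6-hydroxy-2-(prop-1-en-2-yl)-2,3-dihydro-1-benzofuran-3-yl (2Z)-4-acetoxy-2-methylbut-2-enoate | C=C(C)[C@@H]1Oc2cc(O)c(C(C)=O)cc2[C@@H]1OC(=O)/C(C)=C\COC(C)=O | target

**Totals**
Total steps: 9. Longest linear sequence: 7 (steps 1–6 and 9).

**Steps most likely to fail, with fallbacks**

Step 4 is the largest risk. The triplet may be quenched by the tethered alkene, may give an oxetane, or the biradical may close at the allyl terminus to a seven-membered ring. If so, the ring is closed ionically: the fallback sets out from 4 and 5 and returns at 10. Chloride 5 is quaternised with tetrahydrothiophene (acetone, rt) to 1-(2-methylprop-2-en-1-yl)thiolan-1-ium chloride F1. Its ylide (NaH, three equivalents to cover both phenols, THF/DMSO, 0 °C) adds to the aldehyde of 4 to give the vinyl epoxide 1-{2,4-dihydroxy-5-[3-(prop-1-en-2-yl)oxiran-2-yl]phenyl}ethan-1-one F2. Only the ortho phenoxide can reach the oxirane, and it opens it at the allylic carbon in the same pot to give 10. The product is expected mainly trans, which does not matter because step 5 removes C3. This detour also removes the selectivity question of step 3.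

Step 6 is the second risk. Ketone 11 may slip into conjugation as the 2-isopropylidene isomer through the same enol that the resolution needs, or the acetyl group may be reduced. If so, the ketone is avoided: the fallback sets out from 10 and returns at 12. The cis racemate of 10 is separated by chromatography and resolved by lipase acylation (Candida antarctica lipase B, vinyl acetate, MTBE, 30 °C). By the Kazlauskas model the 3S enantiomer is acylated to (2S,3S)-5-acetyl-6-hydroxy-2-(prop-1-en-2-yl)-2,3-dihydro-1-benzofuran-3-yl acetate F3. F3 is separated from the unreacted (2R,3R)-alcohol and deacetylated with the same lipase in MeOH to 12. If the enzyme prefers the other enantiomer, 12 is the unreacted alcohol. The yield is capped at half of the cis fraction.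

Step 3 is the third risk. The pKa-based preference for the 2-OH may be modest, and the acetyl group in step 2 could enter at C3 instead of C5. If either happens, the ether is installed before the second carbonyl: the fallback sets out from 1 and 5 and returns at 6. Resorcinol is acetylated (AcOH, ZnCl2, 140 °C) to 1-(2,4-dihydroxyphenyl)ethan-1-one F4. Its only non-chelated OH is alkylated with 5 (K2CO3, acetone, reflux) to 1-{2-hydroxy-4-[(2-methylprop-2-en-1-yl)oxy]phenyl}ethan-1-one F5. Iodination para to the phenol (N-iodosuccinimide, TsOH cat., MeCN, 0 °C) gives 1-{2-hydroxy-5-iodo-4-[(2-methylprop-2-en-1-yl)oxy]phenyl}ethan-1-one F6. Reductive carbonylation (Pd(OAc)2, Xantphos, CO 1 atm, Et3SiH, Na2CO3, DMF, 60 °C) then gives 6, which is acetylated as in step 3.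

**Further compounds**
F1 | step 4 | 1-(2-methylprop-2-en-1-yl)thiolan-1-ium chloride | C=C(C)C[S+]1CCCC1.[Cl-]
F2 | step 4 | 1-{2,4-dihydroxy-5-[3-(prop-1-en-2-yl)oxiran-2-yl]phenyl}ethan-1-one | C=C(C)C1OC1c1cc(C(C)=O)c(O)cc1O
F3 | step 6 | (2S,3S)-5-acetyl-6-hydroxy-2-(prop-1-en-2-yl)-2,3-dihydro-1-benzofuran-3-yl acetate | C=C(C)[C@@H]1Oc2cc(O)c(C(C)=O)cc2[C@@H]1OC(C)=O
F4 | step 3 | 1-(2,4-dihydroxyphenyl)ethan-1-one | CC(=O)c1ccc(O)cc1O
F5 | step 3 | 1-{2-hydroxy-4-[(2-methylprop-2-en-1-yl)oxy]phenyl}ethan-1-one | C=C(C)COc1ccc(C(C)=O)c(O)c1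
F6 | step 3 | 1-{2-hydroxy-5-iodo-4-[(2-methylprop-2-en-1-yl)oxy]phenyl}ethan-1-one | C=C(C)COc1cc(O)c(C(C)=O)cc1I
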